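## The problem

Numbering: isoflavone numbering is used for the target (ring A/C: O1, C2–C8a; ring B: C1'–C6'; pyran ring D: O1'', C2''–C4''). Chromene intermediates use chromene numbering, where C2 = C2'', C4a = C3', C5 = C4', C8 = C1' and C8a = C2'.

The target 22 is a 5,7-dihydroxyisoflavone (rings A and C). Its ring B carries a free hydroxyl at C4' and is fused across C2'–C3' to a 2H-pyran (ring D). Ring D ends in a quaternary carbon C2'' bearing methyl, hydroxymethyl, the ring oxygen and the vinyl carbon C3''. Ring B is therefore a 1,2,3,4-tetrasubstituted benzene joined through C1' to C3 of the pyranone, and the order of its four substituents must be fixed without ambiguity. C2'' is the only stereocentre (S). Nothing else in the molecule can induce it, so it has to enter enantiopure and must never become a reacting centre afterwards. That is a real constraint, because O1''–C2'' is a tertiary ether that is formally allylic and aryl-bound. Acid can ionise it, and the classical thermal chromene synthesis (propargyl Claisen shift, hydrogen shift, oxa-6π closure) passes through a ring-opened dienone in which C2'' is trigonal. Further fragile sites are the electron-rich ring A with free hydroxyls, C2 of the isoflavone (hard nucleophiles add there and open ring C), and the styrene-like C3''=C4'' bond. The enabling feature is that O1 (on C8a), O5 and O7 lie ortho, ortho and para to the C4 carbonyl. This is exactly the activation pattern of a 2,4,6-trifluorobenzoyl group: one ortho fluoride can be displaced from within to close ring C, and the other two afterwards by an alkoxide.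

## Retrosynthesis

**Protecting groups (22 ⇐ 21 ⇐ 20).** Only O–allyl and O–benzyl bonds are cut. The three phenols are carried as allyl ethers, so the last step (21 → 22) runs under neutral conditions with Pd(PPh3)4 and the chromene never meets acid. The primary alcohol is carried as a 4-methoxybenzyl (PMB) ether, removed oxidatively (20 → 21) while all phenols are still masked. A silyl ether was rejected here: next to the tertiary alkoxide needed earlier it can migrate from oxygen to oxygen and expose the primary alkoxide instead.

**Ring A oxygens (20 ⇐ 18).** The C5–O and C7–O bonds are cut back to C–F bonds. This avoids any acyl unit at the phloroglucinol oxidation level, which is electron-rich, easily decarboxylated and needs harsh acylation conditions. In 18 both fluorides are ortho/para to the C4 carbonyl and meta to each other and to O1. The forward step asks for two alkoxide displacements that do not attack C2.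

**Ring C, the strategic cut (18 ⇐ 17).** The O1–C8a bond is cut, giving the open hydroxymethylene ketone 17 with a 2,4,6-trifluorobenzoyl group. The neighbouring cut O1–C2 (classical isoflavone closure) would require a 2-hydroxyaryl ketone, which is the phloroglucinol problem again. The cut C3–C1' (cross-coupling) would require a halochromone and a boron reagent on a crowded ring B. Compound 17 is acyclic at ring C and derives from a symmetric, commercial acid chloride. The forward step asks for O-attack at an ortho fluoride, which ring size and symmetry guarantee.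

**C3–C4 and C2–C3 (17 ⇐ 14 + 15; 14 ⇐ 10 + 12; 12 ⇐ 11).** Cutting C3–C4 gives the enamine 14 and 2,4,6-trifluorobenzoyl chloride 15. Enamine C-acylation followed by hydrolysis delivers the formyl ketone directly, so no deoxybenzoin has to be formylated separately. Cutting the enamine double bond leads to aldehyde 10 and the aminomethyl phosphine oxide 12, which supplies C2 and is made from diphenylphosphine oxide 11. The forward steps ask for C- rather than N-acylation and for a hydrolysis mild enough for the PMB and allyl ethers.

**Ring D (10 ⇐ 8 ⇐ 7).** The aldehyde is traced to nitrile 8. Cutting C4a–C4 of the chromene (C3'–C4'') gives the aryl propargyl ether 7. A gold-catalysed hydroarylation is preferred to the thermal Claisen route because it leaves the O–C2'' bond alone. Only one ortho position is free, so regiochemistry is not in question.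

**Aryl ether (7 ⇐ 4 + 6; 6 ⇐ 5).** The aryl C–O bond is cut to the tertiary propargylic alcohol 4 and 4-(allyloxy)-2-fluorobenzonitrile 6, made from phenol 5. Fluoride displacement forms the ether without touching the stereocentre. A nitrile rather than a formyl group activates the fluoride, because a formyl group would be open to alkynide addition under the basic conditions. The allyloxy group is meta to the leaving fluoride and does not deactivate it.

**Stereocentre (4 ⇐ 3 ⇐ 2 ⇐ 1).** The alkyne is cut back to aldehyde 3, this to diol 2, and 2 to (S)-2-methylglycidol 1 plus 4-methoxybenzyl alcohol. The carbinol carbon of 1 becomes the alkyne and its epoxide CH2 becomes the protected hydroxymethyl group. Tracking the four substituents through the sequence shows that this assignment, starting from the S epoxide, gives S at C2'' of 22. The epoxide oxygen stays on the quaternary carbon throughout.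

## Roads not taken

**Alternative 1: benzannulation of ring B.** Ring B is dismantled completely by cutting C1'–C2', C2'–C3', C4'–C5' and C5'–C6'. This leaves the diazo enone A2 (chromone complete, ring A oxygens as methoxymethyl ethers) and the siloxyalkyne A3 carrying the future C3' side chain. In the forward step, irradiation of A2 triggers a Wolff rearrangement. Cycloaddition with A3, four-electron ring opening, six-electron ring closure and tautomerisation then give phenol A1.
- Merits: every substituent of the tetrasubstituted ring is placed by mechanism rather than by directing effects, ring A is at its final oxidation level from the start, and the route is convergent. On these points this road is better than the chosen plan, which must exchange two fluorides late.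
- Weak points: A1 is achiral and has neither ring D nor C2''. The stereocentre would have to be made late from a trisubstituted alkene by asymmetric oxidation and ring closure (the sequence of Alternative 2), adding several steps after the key step. The chromone of A2 absorbs where diazo ketones are photolysed, and its C2=C3 bond is itself photoreactive. Making A2 by diazo transfer needs base, which threatens C2. A3 is a sensitive skipped enyne, and both partners need multistep syntheses.
- Against this the chosen plan sets a ring B bought as a benzene with its substituents already in order (5), and a stereocentre installed in step 1.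

**Alternative 2: epoxide opening by the C2' phenol.** The O1''–C2'' bond is cut, leading to the (2S,3S)-epoxy alcohol A5. In the forward step, catalytic camphorsulfonic acid lets the C2' phenol attack the tertiary epoxide carbon with inversion, in the 6-endo mode, to give the chroman A4.
- Merits: the stereocentre comes from a catalytic asymmetric epoxidation (Ti(Oi-Pr)4, diethyl tartrate, t-BuOOH), so either enantiomer is available at will. Here this road is better than the chosen plan, which depends on the supply of 1.
- Weak points: the reacting carbon is C2'' itself. The 6-endo preference relies on cationic character at that carbon, which the hydroxymethyl group reduces, so 5-exo attack at C3'' competes. To the extent that the carbon is cationic, inversion is no longer clean. A4 is also at the wrong oxidation level: the C3'' hydroxyl must be told apart from the primary one, activated and eliminated next to a quaternary carbon, which costs at least three further steps.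
- Against this the chosen plan never makes C2'' a reacting centre and obtains the C3''=C4'' bond directly from an alkyne.

**Alternative 3: alkyne hydroarylation as the strategic step.** The C3'–C4'' bond is cut, leading to the enantiopure aryl propargyl ether A7. In the forward step, Ph3PAuNTf2 (monovalent gold) activates the terminal alkyne and C3' attacks its terminal carbon, giving the chromene aldehyde A6.
- Merits: the closure is mild, the C2''–O bond is untouched, and only one ortho position is free. In this respect the road is as good as the chosen plan; the same transformation is adopted in step 6 (7 → 8).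
- Weak points: as a strategy it solves ring D only. Rings A and C would still have to be attached by an acyl donor at the phloroglucinol oxidation level or by a cross-coupling on a crowded arene. The silyl ether in A7 sits next to the tertiary alkoxide needed to make it and can migrate. The formyl group is exposed to alkynide addition during ether formation. The methoxymethyl ether in A6 needs acid at the end.
- The chosen plan keeps this ring closure, replaces silyl, methoxymethyl and formyl by PMB, allyl and nitrile, and adds the fluoride-based assembly of rings A and C.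

Key step: step 11

Remark on the chemistry: the geometry of the transient enaminone 16 is taken as E but does not matter, since hydrolysis gives the same chelated enol 17.

## Route

Step 1
Reactants: 1 (S)-2-methylglycidol
Product: 2 (2S)-3-[(4-methoxybenzyl)oxy]-2-methylpropane-1,2-diol
Conditions: 4-methoxybenzyl alcohol (5 equiv), NaH (0.2 equiv), neat, 70 °C
Reagents that add atoms: 4-methoxybenzyl alcohol, COc1ccc(CO)cc1
Why: Base-mediated SN2 opening of the epoxide at its CH2 carbon by the benzylic alkoxide; the quaternary carbon is not attacked and the Payne rearrangement of the glycidol alkoxide is degenerate (it returns the same enantiomer), so the configuration is kept and the two hydroxymethyl arms are differentiated.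

Step 2
Reactants: 2 (2S)-3-[(4-methoxybenzyl)oxy]-2-methylpropane-1,2-diol
Product: 3 (2R)-2-hydroxy-3-[(4-methoxybenzyl)oxy]-2-methylpropanal
Conditions: SO3·pyridine, DMSO, i-Pr2NEt, CH2Cl2, 0 °C
Reagents that add atoms: none
Why: Parikh–Doering oxidation acts on the primary alcohol only, the tertiary hydroxyl being inert; the α-carbon carries no hydrogen, so the aldehyde cannot enolise or epimerise (the descriptor changes to R by priority only).

Step 3
Reactants: 3 (2R)-2-hydroxy-3-[(4-methoxybenzyl)oxy]-2-methylpropanal
Product: 4 (2S)-1-[(4-methoxybenzyl)oxy]-2-methylbut-3-yn-2-ol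
Conditions: MeC(O)C(N2)P(O)(OMe)2, K2CO3, MeOH, 0 °C → rt
Reagents that add atoms: dimethyl (1-diazo-2-oxopropyl)phosphonate (Ohira–Bestmann reagent), COP(=O)(OC)C(=[N+]=[N-])C(C)=O
Why: Seyferth–Gilbert homologation in the Ohira–Bestmann variant converts the aldehyde into the terminal alkyne under mild carbonate conditions that tolerate a free hydroxyl; the quaternary stereocentre takes no part.

Step 4
Reactants: 5 2-fluoro-4-hydroxybenzonitrile
Product: 6 4-(allyloxy)-2-fluorobenzonitrile
Conditions: allyl bromide, K2CO3, DMF, rt
Reagents that add atoms: allyl bromide, C=CCBr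
Why: Williamson etherification of an acidic phenol; the phenoxide is too weak a nucleophile to displace the fluoride of a second molecule at room temperature.

Step 5
Reactants: 4 (2S)-1-[(4-methoxybenzyl)oxy]-2-methylbut-3-yn-2-ol; 6 4-(allyloxy)-2-fluorobenzonitrile
Product: 7 4-(allyloxy)-2-{[(2S)-1-[(4-methoxybenzyl)oxy]-2-methylbut-3-yn-2-yl]oxy}benzonitrile
Conditions: NaH, DMF, 0 °C; then 6, 0 °C → rt
Reagents that add atoms: none
Why: Nucleophilic aromatic substitution (addition–elimination) by the sodium alkoxide of the tertiary propargylic alcohol on a fluoride ortho to a nitrile, a known way to aryl 1,1-disubstituted propargyl ethers; the allyloxy group is meta to the leaving fluoride and does not deactivate it. The C–O bond at the stereocentre is not broken, so the configuration is retained, and the PMB ether, unlike a silyl ether, cannot migrate to the alkoxide.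

Step 6
Reactants: 7 4-(allyloxy)-2-{[(2S)-1-[(4-methoxybenzyl)oxy]-2-methylbut-3-yn-2-yl]oxy}benzonitrile
Product: 8 (2S)-5-(allyloxy)-2-{[(4-methoxybenzyl)oxy]methyl}-2-methyl-2H-chromene-8-carbonitrile
Conditions: Ph3PAuNTf2 (3 mol %), CH2Cl2, rt
Reagents that add atoms: none
Why: Gold-catalysed intramolecular alkyne hydroarylation (6-endo-dig) of an aryl propargyl ether: the only free ortho carbon, activated by its two flanking oxygens, attacks the terminal alkyne carbon and protodeauration gives the 2H-chromene. The propargylic C–O bond is never broken, so C2 stays S, in contrast to the thermal Claisen route.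

Step 7
Reactants: 8 (2S)-5-(allyloxy)-2-{[(4-methoxybenzyl)oxy]methyl}-2-methyl-2H-chromene-8-carbonitrile
Product: 10 (2S)-5-(allyloxy)-2-{[(4-methoxybenzyl)oxy]methyl}-2-methyl-2H-chromene-8-carbaldehyde, via N-diisobutylalumino aldimine 9 (not isolated)
Conditions: i-Bu2AlH, toluene, −78 → −20 °C; then 1 M HCl, 0 °C
Reagents that add atoms: water, O
Why: Partial reduction of an aryl nitrile by i-Bu2AlH stops at the N-aluminated imine, which cold dilute acid hydrolyses to the aldehyde; the chromene alkene and the allyl and PMB ethers are inert to the hydride at low temperature.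

Step 8
Reactants: 11 diphenylphosphine oxide
Product: 12 (morpholin-4-ylmethyl)diphenylphosphine oxide
Conditions: (CH2O)n, morpholine, toluene, 80 °C
Reagents that add atoms: formaldehyde (as paraformaldehyde), C=O; morpholine, C1COCCN1
Why: Three-component phospha-Mannich (Kabachnik–Fields type) condensation of a secondary phosphine oxide with formaldehyde and a secondary amine.

Step 9
Reactants: 10 (2S)-5-(allyloxy)-2-{[(4-methoxybenzyl)oxy]methyl}-2-methyl-2H-chromene-8-carbaldehyde; 12 (morpholin-4-ylmethyl)diphenylphosphine oxide
Product: 14 4-[(E)-2-{(2S)-5-(allyloxy)-2-{[(4-methoxybenzyl)oxy]methyl}-2-methyl-2H-chromen-8-yl}ethenyl]morpholine, via lithium alkoxide of the β-hydroxy phosphine oxide adduct 13 (not isolated)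
Conditions: 12, n-BuLi, THF, −78 °C; then 10; then KOt-Bu, −78 °C → rt
Reagents that add atoms: none
Why: Horner–Wittig olefination with the lithiated α-amino phosphine oxide; after exchange to the potassium alkoxide the adduct loses diphenylphosphinate to give the conjugated (E)-enamine, a one-carbon homologation that arrives directly at the enamine. The enamine is used without chromatography.

Step 10
Reactants: 14 4-[(E)-2-{(2S)-5-(allyloxy)-2-{[(4-methoxybenzyl)oxy]methyl}-2-methyl-2H-chromen-8-yl}ethenyl]morpholine; 15 2,4,6-trifluorobenzoyl chloride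
Product: 17 (Z)-2-[(2S)-5-(allyloxy)-2-{[(4-methoxybenzyl)oxy]methyl}-2-methyl-2H-chromen-8-yl]-3-hydroxy-1-(2,4,6-trifluorophenyl)prop-2-en-1-one, via morpholine enaminone 16 (not isolated)
Conditions: 15, Et3N, CH2Cl2, 0 °C → rt; then 1 M HCl, THF, rt
Reagents that add atoms: water, O
Why: Stork enamine acylation: the β-carbon of the enamine (the one bearing the aryl group) attacks the acid chloride, which has no α-hydrogen and cannot form a ketene, and Et3N takes up HCl. Dilute acid then hydrolyses the vinylogous amide to the formyl ketone, which rests as the hydrogen-bonded Z enol; PMB and allyl ethers withstand these conditions.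

Step 11
Reactants: 17 (Z)-2-[(2S)-5-(allyloxy)-2-{[(4-methoxybenzyl)oxy]methyl}-2-methyl-2H-chromen-8-yl]-3-hydroxy-1-(2,4,6-trifluorophenyl)prop-2-en-1-one
Product: 18 3-[(2S)-5-(allyloxy)-2-{[(4-methoxybenzyl)oxy]methyl}-2-methyl-2H-chromen-8-yl]-5,7-difluoro-4H-chromen-4-one
Conditions: K2CO3, DMF (dry, 0.05 M), rt → 50 °C
Reagents that add atoms: none
Why: K2CO3 deprotonates the chelated enol of 17; the enolate oxygen adds to the fluorine-bearing carbon ortho to the ketone (the future C8a), giving a Meisenheimer anion delocalised onto the C4 carbonyl and stabilised inductively by the two other fluorines, and loss of fluoride restores the arene and forms the O1–C8a bond. The closest known reaction type is the base-mediated cyclisation of 2-fluorobenzoyl 1,3-dicarbonyl enolates to chromones (and of the corresponding enamines to 4-quinolones) by intramolecular nucleophilic aromatic substitution. Ring C closes in the 6-exo-trig mode of an addition–elimination. No stereocentre is formed, and C2'' is remote from the reacting atoms and not at risk. The step needs O- rather than C-attack, which ring size secures because attack through C3 would give a four-membered ring. It needs ortho rather than para attack, which geometry secures because the para fluoride cannot be reached from within, and the two ortho fluorides are equivalent by symmetry. Intermolecular displacement is held back by dilution, and dry carbonate avoids retro-Claisen loss of the formyl carbon. The two remaining fluorides end up at C5 and C7, ortho and para to the chromone carbonyl.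

Step 12
Reactants: 18 3-[(2S)-5-(allyloxy)-2-{[(4-methoxybenzyl)oxy]methyl}-2-methyl-2H-chromen-8-yl]-5,7-difluoro-4H-chromen-4-one
Product: 20 5,7-bis(allyloxy)-3-[(2S)-5-(allyloxy)-2-{[(4-methoxybenzyl)oxy]methyl}-2-methyl-2H-chromen-8-yl]-4H-chromen-4-one, via 7-allyloxy-5-fluoro isoflavone 19 (not isolated)
Conditions: allyl alcohol, NaH, THF, 0 → 50 °C
Reagents that add atoms: allyl alcohol, C=CCO
Why: Two successive nucleophilic aromatic substitutions by sodium allyloxide at C7 (para to C4=O) and C5 (ortho to C4=O); the first allyloxy group is meta to the remaining fluoride and so does not cancel its activation. Allyl is chosen because it stays a neutral ether during the second displacement and comes off later without acid or base.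

Step 13
Reactants: 20 5,7-bis(allyloxy)-3-[(2S)-5-(allyloxy)-2-{[(4-methoxybenzyl)oxy]methyl}-2-methyl-2H-chromen-8-yl]-4H-chromen-4-one
Product: 21 5,7-bis(allyloxy)-3-[(2S)-5-(allyloxy)-2-(hydroxymethyl)-2-methyl-2H-chromen-8-yl]-4H-chromen-4-one
Conditions: DDQ, CH2Cl2–pH 7 buffer (10:1), 0 °C → rt
Reagents that add atoms: none
Why: Oxidative cleavage of the PMB ether by DDQ (benzylic oxidation to the oxocarbenium ion, then hydrolysis); aryl allyl ethers are inert, the chromene has no hydrogen at C2 to lose, and the step is placed before any phenol is set free.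

Step 14
Reactants: 21 5,7-bis(allyloxy)-3-[(2S)-5-(allyloxy)-2-(hydroxymethyl)-2-methyl-2H-chromen-8-yl]-4H-chromen-4-one
Product: 22 5,7-dihydroxy-3-[(2S)-5-hydroxy-2-(hydroxymethyl)-2-methyl-2H-chromen-8-yl]-4H-chromen-4-one (CNP0141863.1)
Conditions: Pd(PPh3)4 (5 mol %), morpholine, THF, rt
Reagents that add atoms: none
Why: Tsuji–Trost deallylation: zerovalent palladium ionises the three aryl allyl ethers to π-allyl complexes that morpholine captures. The ring D ether, although formally allylic, is tertiary and its C–O bond lies in the nodal plane of the C3''=C4'' π bond, so it is not ionised; the neutral conditions spare the chromene and the free phloroglucinol ring.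

## Compound list

1 | (S)-2-methylglycidol, [(2S)-2-methyloxiran-2-yl]methanol | OC[C@@]1(C)CO1 | starting material
2 | (2S)-3-[(4-methoxybenzyl)oxy]-2-methylpropane-1,2-diol | OC[C@@](O)(C)COCc1ccc(OC)cc1 | intermediate
3 | (2R)-2-hydroxy-3-[(4-methoxybenzyl)oxy]-2-methylpropanal | O=C[C@@](O)(C)COCc1ccc(OC)cc1 | intermediate
4 | (2S)-1-[(4-methoxybenzyl)oxy]-2-methylbut-3-yn-2-ol | C#C[C@@](O)(C)COCc1ccc(OC)cc1 | intermediate
5 | 2-fluoro-4-hydroxybenzonitrile | N#Cc1ccc(O)cc1F | starting material
6 | 4-(allyloxy)-2-fluorobenzonitrile | N#Cc1ccc(OCC=C)cc1F | intermediate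
7 | 4-(allyloxy)-2-{[(2S)-1-[(4-methoxybenzyl)oxy]-2-methylbut-3-yn-2-yl]oxy}benzonitrile | C#C[C@@](Oc1cc(OCC=C)ccc1C#N)(C)COCc1ccc(OC)cc1 | intermediate
8 | (2S)-5-(allyloxy)-2-{[(4-methoxybenzyl)oxy]methyl}-2-methyl-2H-chromene-8-carbonitrile | C[C@@]1(COCc2ccc(OC)cc2)C=Cc2c(OCC=C)ccc(C#N)c2O1 | intermediate
9 | N-(diisobutylalumino) aldimine of aldehyde 10 | C[C@@]1(COCc2ccc(OC)cc2)C=Cc2c(OCC=C)ccc(C=N[Al](CC(C)C)CC(C)C)c2O1 | intermediate (not isolated)
10 | (2S)-5-(allyloxy)-2-{[(4-methoxybenzyl)oxy]methyl}-2-methyl-2H-chromene-8-carbaldehyde | C[C@@]1(COCc2ccc(OC)cc2)C=Cc2c(OCC=C)ccc(C=O)c2O1 | intermediate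
11 | diphenylphosphine oxide | O=[PH](c1ccccc1)c1ccccc1 | starting material
12 | (morpholin-4-ylmethyl)diphenylphosphine oxide | O=P(CN1CCOCC1)(c1ccccc1)c1ccccc1 | intermediate
13 | lithium alkoxide of 2-(diphenylphosphoryl)-2-(morpholin-4-yl)-1-[(2S)-chromen-8-yl]ethanol (adduct of 10 and lithiated 12; mixture of diastereomers at the two new carbons) | C[C@@]1(COCc2ccc(OC)cc2)C=Cc2c(OCC=C)ccc(C([O-])C(N3CCOCC3)P(=O)(c3ccccc3)c3ccccc3)c2O1.[Li+] | intermediate (not isolated)
14 | 4-[(E)-2-{(2S)-5-(allyloxy)-2-{[(4-methoxybenzyl)oxy]methyl}-2-methyl-2H-chromen-8-yl}ethenyl]morpholine | C[C@@]1(COCc2ccc(OC)cc2)C=Cc2c(OCC=C)ccc(/C=C/N3CCOCC3)c2O1 | intermediate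
15 | 2,4,6-trifluorobenzoyl chloride | O=C(Cl)c1c(F)cc(F)cc1F | starting material
16 | (E)-2-[(2S)-5-(allyloxy)-2-{[(4-methoxybenzyl)oxy]methyl}-2-methyl-2H-chromen-8-yl]-3-(morpholin-4-yl)-1-(2,4,6-trifluorophenyl)prop-2-en-1-one | C[C@@]1(COCc2ccc(OC)cc2)C=Cc2c(OCC=C)ccc(/C(=C\N3CCOCC3)C(=O)c3c(F)cc(F)cc3F)c2O1 | intermediate (not isolated)
17 | (Z)-2-[(2S)-5-(allyloxy)-2-{[(4-methoxybenzyl)oxy]methyl}-2-methyl-2H-chromen-8-yl]-3-hydroxy-1-(2,4,6-trifluorophenyl)prop-2-en-1-one (chelated enol) | C[C@@]1(COCc2ccc(OC)cc2)C=Cc2c(OCC=C)ccc(/C(=C/O)C(=O)c3c(F)cc(F)cc3F)c2O1 | intermediate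
18 | 3-[(2S)-5-(allyloxy)-2-{[(4-methoxybenzyl)oxy]methyl}-2-methyl-2H-chromen-8-yl]-5,7-difluoro-4H-chromen-4-one | C[C@@]1(COCc2ccc(OC)cc2)C=Cc2c(OCC=C)ccc(-c3coc4cc(F)cc(F)c4c3=O)c2O1 | intermediate
19 | 7-(allyloxy)-3-[(2S)-5-(allyloxy)-2-{[(4-methoxybenzyl)oxy]methyl}-2-methyl-2H-chromen-8-yl]-5-fluoro-4H-chromen-4-one | C[C@@]1(COCc2ccc(OC)cc2)C=Cc2c(OCC=C)ccc(-c3coc4cc(OCC=C)cc(F)c4c3=O)c2O1 | intermediate (not isolated)
20 | 5,7-bis(allyloxy)-3-[(2S)-5-(allyloxy)-2-{[(4-methoxybenzyl)oxy]methyl}-2-methyl-2H-chromen-8-yl]-4H-chromen-4-one | C[C@@]1(COCc2ccc(OC)cc2)C=Cc2c(OCC=C)ccc(-c3coc4cc(OCC=C)cc(OCC=C)c4c3=O)c2O1 | intermediate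
21 | 5,7-bis(allyloxy)-3-[(2S)-5-(allyloxy)-2-(hydroxymethyl)-2-methyl-2H-chromen-8-yl]-4H-chromen-4-one | C[C@@]1(CO)C=Cc2c(OCC=C)ccc(-c3coc4cc(OCC=C)cc(OCC=C)c4c3=O)c2O1 | intermediate
22 | 5,7-dihydroxy-3-[(2S)-5-hydroxy-2-(hydroxymethyl)-2-methyl-2H-chromen-8-yl]-4H-chromen-4-one (CNP0141863.1) | C[C@@]1(CO)C=Cc2c(O)ccc(-c3coc4cc(O)cc(O)c4c3=O)c2O1 | target

## Step count and least certain steps

Total step count: 14. Longest linear sequence: 12 steps (steps 1, 2, 3, 5, 6, 7, 9, 10, 11, 12, 13, 14, from 1). Steps 4 and 8 supply side components.

**Step 11 (key step).** The most likely failures are two. The enolate of one molecule may displace the para fluoride of another, which no intramolecular path can reach and which is the most exposed position toward external nucleophiles. Hydroxide from damp carbonate may cause retro-Claisen loss of the formyl carbon. The fallback removes the para fluoride before the ring is closed and sets out from enamine 14. Commercial 2,6-difluoro-4-hydroxybenzoic acid is bis-allylated (allyl bromide, K2CO3, DMF) to allyl 4-(allyloxy)-2,6-difluorobenzoate F1. Saponification (LiOH, aqueous THF) gives 4-(allyloxy)-2,6-difluorobenzoic acid F2, and (COCl)2 with catalytic DMF gives 4-(allyloxy)-2,6-difluorobenzoyl chloride F3. Acylation of 14 with F3 as in step 10 gives the enaminone F4, and acid hydrolysis gives the hydroxymethylene ketone F5. Only the two ring-closing fluorides are now present, so F5 can be cyclised with K2CO3 in DMF at 60–80 °C. The route is rejoined at 19, which is isolated and needs only the C5 displacement of step 12 to reach 20.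

**Step 12.** The most likely failure is conjugate addition of allyloxide to C2 of the isoflavone, opening ring C and expelling the C2 carbon as a formate. The second displacement at C5 is slower than the first and may stall at 19, leaving time for this. The fallback carries out the fluoride exchange before ring C exists. It sets out from enaminone 16, isolated from step 10 instead of being hydrolysed; this vinylogous amide has no ring to open. Sodium allyloxide (2 equiv, THF) replaces the para and one of the two equivalent ortho fluorides to give the 2,4-bis(allyloxy)-6-fluorobenzoyl enaminone F6. Acid hydrolysis gives the hydroxymethylene ketone F7, and K2CO3 in DMF at 80–100 °C closes ring C through the remaining ortho fluoride. The route is rejoined at 20.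

**Step 10.** The most likely failures are N-acylation followed by hydrolytic return of the moisture-sensitive enamine to the aldehyde level, slow C-acylation at the hindered aryl-conjugated β-carbon, and double acylation. The fallback builds the ketone first and adds the formyl carbon last, setting out from 14. Buffered aqueous acetic acid hydrolyses 14 to the arylacetaldehyde F8. Addition of 2,4,6-trifluorophenylmagnesium chloride (from 1-bromo-2,4,6-trifluorobenzene and i-PrMgCl·LiCl, −40 °C) gives the carbinol F9, and Dess–Martin periodinane oxidises it to the deoxybenzoin F10. Claisen formylation (ethyl formate, NaH, THF, 0 °C, cold acidic quench) rejoins the route at 17.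

**Step 5.** The most likely failure is deprotonation of the terminal alkyne by the hindered tertiary alkoxide, whose addition to the arene is slow. The alkynide can then add to the nitrile, or the alkoxide can fragment on warming. The fallback caps the alkyne and sets out from 4. Double deprotonation (n-BuLi, 2 equiv, THF, −78 °C) and i-Pr3SiCl give the C-silylated alkynol F11. The same fluoride displacement on 6 (NaH, DMF) gives the silylated aryl ether F12, and Bu4NF in THF removes the silyl group to rejoin the route at 7.

**Step 6.** The most likely failure is ionisation of the tertiary propargylic C–O bond by the Lewis-acidic gold centre, since 2-cyanophenoxide is a fair leaving group. This would erode the configuration or cleave the side chain, and nitrile coordination may slow the catalyst enough for it to compete. The fallback closes the ring with an iodonium electrophile and sets out from 7. I2 and NaHCO3 in MeNO2 at rt effect 6-endo iodocyclisation to the 3-iodochromene F13 (descriptor 2R by priority, same spatial arrangement). Radical deiodination (Bu3SnH, catalytic AIBN, toluene, 80 °C) rejoins the route at 8.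

## Further compounds

F1 | step 11 | allyl 4-(allyloxy)-2,6-difluorobenzoate | C=CCOC(=O)c1c(F)cc(OCC=C)cc1F
F2 | step 11 | 4-(allyloxy)-2,6-difluorobenzoic acid | OC(=O)c1c(F)cc(OCC=C)cc1F
F3 | step 11 | 4-(allyloxy)-2,6-difluorobenzoyl chloride | O=C(Cl)c1c(F)cc(OCC=C)cc1F
F4 | step 11 | (E)-1-[4-(allyloxy)-2,6-difluorophenyl]-2-[(2S)-5-(allyloxy)-2-{[(4-methoxybenzyl)oxy]methyl}-2-methyl-2H-chromen-8-yl]-3-(morpholin-4-yl)prop-2-en-1-one | C[C@@]1(COCc2ccc(OC)cc2)C=Cc2c(OCC=C)ccc(/C(=C\N3CCOCC3)C(=O)c3c(F)cc(OCC=C)cc3F)c2O1
F5 | step 11 | (Z)-1-[4-(allyloxy)-2,6-difluorophenyl]-2-[(2S)-5-(allyloxy)-2-{[(4-methoxybenzyl)oxy]methyl}-2-methyl-2H-chromen-8-yl]-3-hydroxyprop-2-en-1-one | C[C@@]1(COCc2ccc(OC)cc2)C=Cc2c(OCC=C)ccc(/C(=C/O)C(=O)c3c(F)cc(OCC=C)cc3F)c2O1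
F6 | step 12 | (E)-1-[2,4-bis(allyloxy)-6-fluorophenyl]-2-[(2S)-5-(allyloxy)-2-{[(4-methoxybenzyl)oxy]methyl}-2-methyl-2H-chromen-8-yl]-3-(morpholin-4-yl)prop-2-en-1-one | C[C@@]1(COCc2ccc(OC)cc2)C=Cc2c(OCC=C)ccc(/C(=C\N3CCOCC3)C(=O)c3c(F)cc(OCC=C)cc3OCC=C)c2O1
F7 | step 12 | (Z)-1-[2,4-bis(allyloxy)-6-fluorophenyl]-2-[(2S)-5-(allyloxy)-2-{[(4-methoxybenzyl)oxy]methyl}-2-methyl-2H-chromen-8-yl]-3-hydroxyprop-2-en-1-one | C[C@@]1(COCc2ccc(OC)cc2)C=Cc2c(OCC=C)ccc(/C(=C/O)C(=O)c3c(F)cc(OCC=C)cc3OCC=C)c2O1
F8 | step 10 | 2-[(2S)-5-(allyloxy)-2-{[(4-methoxybenzyl)oxy]methyl}-2-methyl-2H-chromen-8-yl]acetaldehyde | C[C@@]1(COCc2ccc(OC)cc2)C=Cc2c(OCC=C)ccc(CC=O)c2O1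
F9 | step 10 | 2-[(2S)-5-(allyloxy)-2-{[(4-methoxybenzyl)oxy]methyl}-2-methyl-2H-chromen-8-yl]-1-(2,4,6-trifluorophenyl)ethanol (both epimers at the carbinol carbon) | C[C@@]1(COCc2ccc(OC)cc2)C=Cc2c(OCC=C)ccc(CC(O)c3c(F)cc(F)cc3F)c2O1
F10 | step 10 | 2-[(2S)-5-(allyloxy)-2-{[(4-methoxybenzyl)oxy]methyl}-2-methyl-2H-chromen-8-yl]-1-(2,4,6-trifluorophenyl)ethanone | C[C@@]1(COCc2ccc(OC)cc2)C=Cc2c(OCC=C)ccc(CC(=O)c3c(F)cc(F)cc3F)c2O1
F11 | step 5 | (2S)-1-[(4-methoxybenzyl)oxy]-2-methyl-4-(triisopropylsilyl)but-3-yn-2-ol | CC(C)[Si](C#C[C@@](O)(C)COCc1ccc(OC)cc1)(C(C)C)C(C)C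
F12 | step 5 | 4-(allyloxy)-2-{[(2S)-1-[(4-methoxybenzyl)oxy]-2-methyl-4-(triisopropylsilyl)but-3-yn-2-yl]oxy}benzonitrile | CC(C)[Si](C#C[C@@](Oc1cc(OCC=C)ccc1C#N)(C)COCc1ccc(OC)cc1)(C(C)C)C(C)C
F13 | step 6 | (2R)-5-(allyloxy)-3-iodo-2-{[(4-methoxybenzyl)oxy]methyl}-2-methyl-2H-chromene-8-carbonitrile | C[C@@]1(COCc2ccc(OC)cc2)C(I)=Cc2c(OCC=C)ccc(C#N)c2O1
A1 | alternative 1 | 2'-hydroxy-3'-[(E)-4-(4-methoxybenzyloxy)-3-methylbut-2-enyl]-4'-(triisopropylsilyloxy)-5,7-bis(methoxymethoxy)isoflavone | Oc1c(C/C=C(\C)COCc2ccc(OC)cc2)c(O[Si](C(C)C)(C(C)C)C(C)C)ccc1-c1coc2cc(OCOC)cc(OCOC)c2c1=O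
A2 | alternative 1 | (E)-4-[5,7-bis(methoxymethoxy)-4-oxo-4H-chromen-3-yl]-1-diazobut-3-en-2-one | [N-]=[N+]=CC(=O)/C=C/c1coc2cc(OCOC)cc(OCOC)c2c1=O
A3 | alternative 1 | (E)-triisopropyl{[6-(4-methoxybenzyloxy)-5-methylhex-4-en-1-yn-1-yl]oxy}silane | CC(C)[Si](C(C)C)(C(C)C)OC#CC/C=C(\C)COCc1ccc(OC)cc1
A4 | alternative 2 | 3-[(2R,3S)-3-hydroxy-2-(hydroxymethyl)-5-(methoxymethoxy)-2-methyl-3,4-dihydro-2H-chromen-8-yl]-5,7-bis(methoxymethoxy)-4H-chromen-4-one | C[C@@]1(CO)[C@@H](O)Cc2c(OCOC)ccc(-c3coc4cc(OCOC)cc(OCOC)c4c3=O)c2O1
A5 | alternative 2 | 3-{2-hydroxy-3-{[(2S,3S)-3-(hydroxymethyl)-3-methyloxiran-2-yl]methyl}-4-(methoxymethoxy)phenyl}-5,7-bis(methoxymethoxy)-4H-chromen-4-one | C[C@@]1(CO)O[C@H]1Cc1c(O)c(-c2coc3cc(OCOC)cc(OCOC)c3c2=O)ccc1OCOC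
A6 | alternative 3 | (2S)-2-{[(tert-butyldimethylsilyl)oxy]methyl}-5-(methoxymethoxy)-2-methyl-2H-chromene-8-carbaldehyde | C[C@@]1(CO[Si](C)(C)C(C)(C)C)C=Cc2c(OCOC)ccc(C=O)c2O1
A7 | alternative 3 | 2-{[(2S)-1-[(tert-butyldimethylsilyl)oxy]-2-methylbut-3-yn-2-yl]oxy}-4-(methoxymethoxy)benzaldehyde | C#C[C@@](Oc1cc(OCOC)ccc1C=O)(C)CO[Si](C)(C)C(C)(C)C
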